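Start with an easy step: substrate and reagent are stirred together, the reagent in portions, and target and side product appear. In a finished run, dividing one product by the other costs nothing.

| flask | substrate | reagent | remark | time |
|---|---|---|---|---|
| eta | 0.17 M | 0.325 M (in portions, 2) | run made earlier; portions every 20 min |  |
| zeta | 0.38 M | 0.325 M (in portions, 2) | run made earlier; portions every 20 min |  |
| delta | 0.25 M | 0.49 M (in portions, 2) | run made earlier; portions every 20 min |  |
| flask | 0.25 M | 0.325 M (in portions, 2) | the portions of reagent follow each other after 20 min, the first at the start | 20 h |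

| run | time / h | target / % | side product / % |
|---|---|---|---|
| eta | 2.00 | 79.9 | 18.7 |
| eta | 5.00 | 81.3 | 20.4 |
| eta | 10.0 | 79.3 | 18.3 |
| eta | 15.0 | 80.2 | 19.5 |
| eta | 20.0 | 79.8 | 20.6 |
| zeta | 2.00 | 62.9 | 17.4 |
| zeta | 5.00 | 66.6 | 18.2 |
| zeta | 10.0 | 68.1 | 17.5 |
| zeta | 15.0 | 68.3 | 15.8 |
| zeta | 20.0 | 68.5 | 18.2 |
| delta | 2.00 | 73.9 | 25.6 |
| delta | 5.00 | 73.7 | 25.9 |
| delta | 10.0 | 73.5 | 25.9 |
| delta | 15.0 | 73.8 | 25.6 |
| delta | 20.0 | 73.1 | 25.9 |

(each reading ± 0.5 percentage points)

- the reaction counts as stopped when no species that holds the substrate changes by six tenths of a point or more over the second half of the time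

- the state of affairs at 20 h: stopped, and by what, or still going (the reagent has run out first / it is still moving / all of the substrate has reacted / forward and back rates have come level)
- the target standing at 20 h, as a percentage of the substrate charged
- the side product standing at 20 h, as a percentage of the substrate charged

Delta has finished by its first reading: both products stand flat from 2.00 h to 20.0 h. Their ratio in a finished run can be read without following how each product formed. The ratio of side product to target, divided by the reagent charge, with two portions 20 min apart, is here the selectivity factor b. Delta's mean readings give b = 0.715 L mol⁻¹. For eta, b times the charge gives 0.232, and eta's mean readings give 0.243, so b can be frozen.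

Zeta goes on moving after its first reading: target gains 3.7 percentage points from 2.00 h to 5.00 h, then 1.5 points by 10.0 h. Its products at 20.0 h hold 0.329 M of substrate against 0.325 M of reagent charged, which reads as one reagent per product. The flask charges 0.325 M of reagent to 0.25 M of substrate, so the substrate should go first. Its ratio is then 0.232, which gives 81.1% target and 18.9% side product.

The forecast says all of the substrate has reacted, with 79.7% target and 20% side product: “The flask should sit near 0.25, giving about 80/20.”

The flask gives all of the substrate has reacted, with 81.1% target and 18.7% side product, and 23% of the charged reagent stands at 20.0 h. Its ratio, 0.231, divided by the charge returns b as 0.709 L mol⁻¹.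

    substrate → intermediate A (k = 1.12 min⁻¹)
    reagent + intermediate A → target (k = 0.205 L mol⁻¹ min⁻¹)
    substrate + reagent → intermediate B (k = 1.92 L mol⁻¹ min⁻¹)
    substrate → decomposition product (k = 1.80 × 10⁻⁴ min⁻¹)
    reagent + intermediate B ⇌ intermediate C (K = 11.2 L mol⁻¹, k = 0.0111 L mol⁻¹ min⁻¹)
    intermediate B → side product (k = 0.0717 min⁻¹)

With 0.55 M of reagent, b gives a ratio of 0.393, so 71.8% target and 28.2% side product. That neighbour computes to 71.3% and 28.4%.

(The numbers in the tables were computed for substances that don't exist; scatter was added.)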